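**Plan**

- Retrosynthesis: the C16 carbinol goes back to C16=C17 and C14 to a ketone. C13–C16 is cut (ring D), then C8–C9 and C11–C12 are cut together (rings B and C). This leaves ring A with a C5 arm and a C10 vinyl sulfone; the arm is cut at C8–C15, C6–C8 and C5–C6, and ring A at C4–C18 and its Michael/Dieckmann bonds (C10–C1, C10–C5, C3–C4).
- Enabling feature: ring C (C8, C9, C11–C14) shares only the edge C8–C9 with ring B, and C14 lies between the future bridgeheads C8 and C13. With an enol ether at C14, ring C is the cyclohexene adduct of the 2-silyloxydiene C8=C14–C13=C12 (on the C5 arm) and the dienophile C9=C11 (on C10).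
- Forward order: ring A (steps 1–8); the C5 arm with C6 and the C8 propargyl group (9–14); vinyl sulfone, vinyl ketone, silyloxydiene (15–20); rings B and C in one step (21); ring D (22); C16 hydration, removal of the C14 oxygen and the sulfone, deprotection (23–28).
- Stereochemistry: C5 from a rhodium/(S)-BINAP conjugate vinylation; C4 from alkylation anti to C5; C3 from a catalyst-controlled (CBS) reduction; C10 from a lactonisation open only to the ester cis to the C3 oxygen; C6 from an Evans alkylation; C8 and C9 in the key step (relay from C6 and the cis ring fusion); C13 from the bridge; C16 from exo-face hydration.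

Key step: step 21

Remark: gibberellane locants (C1–C20) are used for the atoms of all intermediates, and the rhodium/(S)-BINAP catalyst is assumed to attack the same enone face as it does in 2-cyclohexenone.

**Route**

Step 1
Reactants: 1 dimethyl malonate; 2 methyl acrylate (2 equiv)
Product: 4 trimethyl 4-oxocyclohexane-1,1,3-tricarboxylate, via tetraester 3 (not isolated)
Conditions: NaOMe (cat.), MeOH, 0 °C to rt; then NaH (1.2 equiv), THF, reflux; AcOH
Reagents that add atoms: none
Why: Double Michael addition of the malonate to two acrylates followed by Dieckmann condensation of the symmetrical tetraester can give only one cyclic β-keto ester, which already holds C10 (diester), C3 (ketone) and C4 (ester, C19); no stereocentre needs control.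

Step 2
Reactants: 4 trimethyl 4-oxocyclohexane-1,1,3-tricarboxylate
Product: 6 trimethyl 4-oxocyclohex-2-ene-1,1,3-tricarboxylate, via selenide 5 (not isolated)
Conditions: PhSeCl, pyridine, CH2Cl2, 0 °C; then 30 % H2O2, 0 °C to rt
Reagents that add atoms: none
Why: α-Selenenylation of the β-keto ester and selenoxide syn-elimination, which can only use the C5 hydrogens, should give the C4=C5 enone, which cannot aromatise because C10 is quaternary.

Step 3
Reactants: 6 trimethyl 4-oxocyclohex-2-ene-1,1,3-tricarboxylate; 7 2,4,6-trivinylcyclotriboroxane–pyridine complex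
Product: 8 trimethyl (2R)-4-oxo-2-vinylcyclohexane-1,1,3-tricarboxylate
Conditions: [Rh(OH)((S)-BINAP)]2 (3 mol %), 1,4-dioxane/H2O (10:1), 35 °C
Reagents that add atoms: none
Why: Hayashi–Miyaura asymmetric 1,4-addition, in which the vinylrhodium–BINAP species adds to C5 of the doubly activated cyclic enone and water protonates the rhodium enolate; the (S)-ligand is expected to select the enone face that gives the C5 configuration of the target.

Step 4
Reactants: 8 trimethyl (2R)-4-oxo-2-vinylcyclohexane-1,1,3-tricarboxylate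
Product: 9 trimethyl (2R,3S)-3-methyl-4-oxo-2-vinylcyclohexane-1,1,3-tricarboxylate
Conditions: K2CO3, MeI, acetone, rt
Reagents that add atoms: iodomethane, CI
Why: C-Alkylation of the β-keto ester enolate should occur anti to the adjacent C5 vinyl group, so that at the new quaternary C4 the methyl group (C18) is trans and the ester (C19) cis to the vinyl group.

Step 5
Reactants: 9 trimethyl (2R,3S)-3-methyl-4-oxo-2-vinylcyclohexane-1,1,3-tricarboxylate
Product: 10 trimethyl (2R,3S,4S)-4-hydroxy-3-methyl-2-vinylcyclohexane-1,1,3-tricarboxylate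
Conditions: (R)-2-methyl-CBS-oxazaborolidine (20 mol %), catecholborane, toluene, −78 to −40 °C; then MeOH, aq. NH4Cl
Reagents that add atoms: none
Why: Corey–Bakshi–Shibata reduction, with quaternary C4 as the large and the C2 methylene as the small ketone substituent, so that the (R)-catalyst should deliver hydride to the face that leaves the C3 hydroxyl cis to the C18 methyl and trans to the C19 ester, independent of the ring conformation, while catecholborane spares the vinyl group and the esters.

Step 6
Reactants: 10 trimethyl (2R,3S,4S)-4-hydroxy-3-methyl-2-vinylcyclohexane-1,1,3-tricarboxylate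
Product: 11 dimethyl 6-methyl-3-oxo-5-vinyl-2-oxabicyclo[2.2.2]octane-4,6-dicarboxylate (lactone from the C3 oxygen to the C10 ester cis to it)
Conditions: p-TsOH·H2O (10 mol %), toluene, reflux, 4 Å molecular sieves
Reagents that add atoms: none
Why: Acid-catalysed intramolecular transesterification in which only the C10 ester that is cis-1,4 to the C3 hydroxyl can reach it (through the boat form), so the two diastereotopic esters are told apart by geometry and C10 becomes a defined stereocentre with the future C9 carbon on the face of the C3 oxygen.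

Step 7
Reactants: 11 dimethyl 6-methyl-3-oxo-5-vinyl-2-oxabicyclo[2.2.2]octane-4,6-dicarboxylate
Product: 12 dimethyl 4-hydroxy-1-(hydroxymethyl)-3-methyl-2-vinylcyclohexane-1,3-dicarboxylate (C9 hydroxymethyl cis to the C3 hydroxyl, trans to vinyl)
Conditions: LiBH4 (1.1 equiv), THF, 0 °C; then H2O
Reagents that add atoms: none
Why: Borohydride reduction of the strained, malonate-type activated lactone carbonyl should be faster than that of the two neopentyl methyl esters, giving the C3 hydroxyl and the C9 primary alcohol.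

Step 8
Reactants: 12 dimethyl 4-hydroxy-1-(hydroxymethyl)-3-methyl-2-vinylcyclohexane-1,3-dicarboxylate
Product: 13 bis(tert-butyldimethylsilyl) ether of 12
Conditions: t-BuMe2SiOTf (2.5 equiv), 2,6-lutidine, CH2Cl2, 0 °C
Reagents that add atoms: tert-butyldimethylsilyl triflate, CC(C)(C)[Si](C)(C)OS(=O)(=O)C(F)(F)F
Why: Silyl triflate silylation, reactive enough for the hindered axial C3 alcohol, protects both hydroxyls in one operation.

Step 9
Reactants: 13 bis(tert-butyldimethylsilyl) ether of 12
Product: 14 primary alcohol (C5 2-hydroxyethyl group, C6H2–C7H2OH)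
Conditions: 9-BBN, THF, rt to 50 °C; then NaOH, H2O2, 0 °C
Reagents that add atoms: hydrogen peroxide, OO
Why: Anti-Markovnikov hydroboration–oxidation of the monosubstituted alkene with a bulky borane that does not reduce esters; no stereocentre is formed.

Step 10
Reactants: 14 primary alcohol
Product: 15 carboxylic acid (C5 carboxymethyl group, C6H2–C7O2H)
Conditions: TEMPO (20 mol %), PhI(OAc)2, MeCN/H2O (1:1), rt
Reagents that add atoms: water, O
Why: Nitroxyl-catalysed oxidation of the primary alcohol through the aldehyde hydrate to the acid, under conditions that leave silyl ethers and esters intact.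

Step 11
Reactants: 15 carboxylic acid; 16 (R)-4-benzyl-2-oxazolidinone
Product: 18 N-acyl oxazolidinone of 15, via mixed pivalic anhydride 17 (not isolated)
Conditions: t-BuCOCl, Et3N, THF, −20 °C; then LiCl, 16, rt
Reagents that add atoms: none
Why: N-Acylation through the mixed anhydride installs the Evans auxiliary, the (R)-enantiomer being the one whose enolate exposes the face needed at C6.

Step 12
Reactants: 18 N-acyl oxazolidinone of 15; 19 tert-butyl bromoacetate
Product: 20 C6-alkylated imide (C8H2–C14O2t-Bu on C6)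
Conditions: NaN(SiMe3)2, THF, −78 °C; then 19, −78 to −40 °C
Reagents that add atoms: none
Why: Evans alkylation, in which the chelated (Z)-sodium enolate is attacked by the bromoacetate on the face opposite the benzyl group, should set C6 as in the target by auxiliary control, overriding any bias from ring A.

Step 13
Reactants: 20 C6-alkylated imide
Product: 21 succinic half-ester (C7 acid, C14 tert-butyl ester)
Conditions: LiOH, H2O2, THF/H2O, 0 °C; Na2SO3; then 1 M HCl
Reagents that add atoms: hydrogen peroxide, OO
Why: Lithium hydroperoxide attacks the exocyclic imide carbonyl selectively, releasing the acid and the auxiliary without epimerising C6 and without touching the tert-butyl or the hindered methyl esters.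

Step 14
Reactants: 21 succinic half-ester; 22 propargyl bromide
Product: 24 C7 methyl ester with C8 propargyl group (C8 epimers), via propargylated acid 23 (not isolated)
Conditions: LiN(i-Pr)2 (2.2 equiv), THF, −78 °C; then 22, −78 to −40 °C; aq. HCl; then Me3SiCHN2, MeOH/toluene, 0 °C
Reagents that add atoms: (trimethylsilyl)diazomethane, C[Si](C)(C)C=[N+]=[N-]
Why: Alkylation of the carboxylate/ester-enolate dianion (succinate half-ester dianion alkylation) deprotonates only α to the tert-butyl ester, so C8 is propargylated while C6 is untouched; the C8 configuration does not matter because C8 becomes trigonal in step 20, and the acid is then methylated by the diazoalkane.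

Step 15
Reactants: 24 C7 methyl ester with C8 propargyl group
Product: 25 C9 primary alcohol
Conditions: HF·pyridine, pyridine, THF, 0 °C
Reagents that add atoms: none
Why: Fluoride desilylation should be much faster at the primary C9 silyl ether than at the hindered secondary C3 silyl ether.

Step 16
Reactants: 25 C9 primary alcohol
Product: 26 C9 aldehyde
Conditions: Dess–Martin periodinane, CH2Cl2, rt
Reagents that add atoms: none
Why: Dess–Martin oxidation of the neopentyl primary alcohol gives the non-enolisable aldehyde on quaternary C10.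

Step 17
Reactants: 26 C9 aldehyde; 27 diethyl (phenylsulfonylmethyl)phosphonate
Product: 28 (E)-vinyl sulfone (C9=C11)
Conditions: NaH, THF, 0 °C; then 26, 0 °C to rt
Reagents that add atoms: none
Why: Horner–Wadsworth–Emmons olefination with the sulfonyl-stabilised phosphonate anion, which is too weakly basic to epimerise C6, should give the (E)-vinyl sulfone.

Step 18
Reactants: 28 (E)-vinyl sulfone
Product: 29 C14 carboxylic acid
Conditions: Me3SiOTf, 2,6-lutidine, CH2Cl2, 0 °C to rt; then H2O
Reagents that add atoms: none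
Why: Silyl triflate cleavage of the tert-butyl ester (loss of isobutene, silyl ester hydrolysed on work-up) spares the methyl esters, the C3 silyl ether, the alkyne and the vinyl sulfone.

Step 19
Reactants: 29 C14 carboxylic acid; 30 tributyl(vinyl)stannane
Product: 32 vinyl ketone (C14 ketone, C13=C12), via acid chloride 31 (not isolated)
Conditions: (COCl)2, DMF (cat.), CH2Cl2, 0 °C; evaporation; then 30, Pd(PPh3)4 (5 mol %), toluene, 60 °C
Reagents that add atoms: none
Why: Stille acylation of the acid chloride with the vinylstannane under zerovalent palladium catalysis gives the vinyl ketone under neutral conditions that the vinyl sulfone and the terminal alkyne tolerate.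

Step 20
Reactants: 32 vinyl ketone
Product: 33 silyl dienol ether (C8=C14(OSi)–C13=C12, C6 cis to the siloxy group)
Conditions: t-BuMe2SiOTf, Et3N, CH2Cl2, −78 to 0 °C
Reagents that add atoms: tert-butyldimethylsilyl triflate, CC(C)(C)[Si](C)(C)OS(=O)(=O)C(F)(F)F
Why: Soft enolisation of the vinyl ketone can only take place toward C8, which gives the cross-conjugated 2-silyloxydiene, merges the C8 epimers and is expected to place the bulky C6 substituent cis to the siloxy group.

Step 21
Reactants: 33 silyl dienol ether
Product: 34 tricyclic silyl enol ether (rings A, B, C; C13=C14 enol ether, C8 propargyl, C11 sulfone)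
Conditions: toluene (0.01 M), BHT, 130 °C, sealed tube
Reagents that add atoms: none
Why: Thermal intramolecular Diels–Alder reaction of the 2-silyloxydiene C8=C14–C13=C12 with the (E)-vinyl sulfone C9=C11, asynchronous, with the nucleophilic diene terminus C8 bonding first to the sulfone β-carbon C9; the closest known reactions are intramolecular Diels–Alder reactions of 2-silyloxydienes with activated alkenes and their stepwise counterpart, the intramolecular double Michael reaction. Ring B (C5, C6, C8, C9, C10) is closed by the C8–C9 bond across the three-atom tether (5-exo in the stepwise picture), and ring C (C8, C9, C11–C14) by the bond pair C8–C9/C11–C12 of the [4+2] addition (6-endo for the second bond). C8 is controlled by C6: allylic 1,3-strain holds H6 in the plane of the tetrasubstituted C8=C14 bond, so the dienophile delivered from C5 adds to the diene face that leaves C15 syn to the C7 ester; C9 follows from the cis B/C fusion (H9 syn to C15), and C11 from suprafacial addition to the (E)-alkene. The step needs the cis-fused, tether-endo mode on that diene face; a trans B/C fusion on a ring B already trans-fused to ring A would be too strained, and the quaternary C10 together with the strongly polarised diene/dienophile pair should let the cycloaddition proceed despite the fully substituted diene terminus.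

Step 22
Reactants: 34 tricyclic silyl enol ether
Product: 35 tetracyclic C14 ketone with C16=C17 exo-methylene
Conditions: Ph3PAuNTf2 (5 mol %), CH2Cl2/MeOH (10:1), rt
Reagents that add atoms: none
Why: Gold-catalysed Conia-ene (5-exo-dig) cyclisation, in which C13 of the silyl enol ether attacks the gold-activated alkyne to form C13–C16 and the bicyclo[3.2.1]octane while methanol takes up the silyl group; the C13 configuration is dictated by the bridge.

Step 23
Reactants: 35 tetracyclic C14 ketone
Product: 36 C16 tertiary alcohol (C17 methyl)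
Conditions: Co(acac)2 (20 mol %), PhSiH3, O2 (1 atm), THF, rt
Reagents that add atoms: dioxygen, O=O
Why: Mukaiyama hydration, in which hydrogen-atom transfer to C17 gives the tertiary C16 radical that dioxygen should trap on the exo face (the side of the C14 bridge), giving the C16 configuration of the target.

Step 24
Reactants: 36 C16 tertiary alcohol
Product: 37 C14 tosylhydrazone
Conditions: TsNHNH2, MeOH, 60 °C
Reagents that add atoms: 4-methylbenzenesulfonohydrazide, Cc1ccc(cc1)S(=O)(=O)NN
Why: Condensation of the angle-strained, non-enolisable bridging ketone with the sulfonyl hydrazide gives the hydrazone without the basic conditions that could trigger a retro-aldol opening of ring D.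

Step 25
Reactants: 37 C14 tosylhydrazone
Product: 38 C14 methylene compound (C11 sulfone retained)
Conditions: catecholborane, CHCl3, 0 °C to rt; then NaOAc·3H2O, reflux
Reagents that add atoms: none
Why: Caglioti-type tosylhydrazone reduction, in which hydride adds to C=N and acetate then induces loss of sulfinate and dinitrogen, converts C14 into a methylene group under conditions that spare the esters, the sulfone and the tertiary alcohol.

Step 26
Reactants: 38 C14 methylene compound
Product: 39 trimethyl ester C3 silyl ether of the target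
Conditions: Na/Hg (6 % Na), Na2HPO4, MeOH/THF, −20 to 0 °C
Reagents that add atoms: none
Why: Reductive desulfonylation with buffered sodium amalgam (electron transfer, C–S cleavage, protonation) removes the C11 sulfone, to which esters and alcohols are inert.

Step 27
Reactants: 39 trimethyl ester C3 silyl ether
Product: 40 trimethyl ester of the target
Conditions: HF (48 % aq.), MeCN, rt
Reagents that add atoms: none
Why: Acidic fluoride cleaves the hindered C3 silyl ether without base, which avoids retro-aldol epimerisation at C3.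

Step 28
Reactants: 40 trimethyl ester of the target
Product: 41 CNP0183110.3
Conditions: LiS-n-Pr (from n-PrSH and n-BuLi), HMPA, rt to 50 °C; then aq. HCl
Reagents that add atoms: none
Why: SN2 demethylation by the thiolate at the methyl carbons, not at the hindered carbonyls, frees the three acids without a strong base at C3 or C6.

**Compound list**

1 | dimethyl malonate | COC(=O)CC(=O)OC | starting material
2 | methyl acrylate | C=CC(=O)OC | starting material
3 | tetramethyl pentane-1,3,3,5-tetracarboxylate | COC(=O)CCC(CCC(=O)OC)(C(=O)OC)C(=O)OC | intermediate (not isolated)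
4 | trimethyl 4-oxocyclohexane-1,1,3-tricarboxylate | COC(=O)C1CC(C(=O)OC)(C(=O)OC)CCC1=O | intermediate
5 | trimethyl 4-oxo-3-(phenylselanyl)cyclohexane-1,1,3-tricarboxylate | COC(=O)C1([Se]c2ccccc2)CC(C(=O)OC)(C(=O)OC)CCC1=O | intermediate (not isolated)
6 | trimethyl 4-oxocyclohex-2-ene-1,1,3-tricarboxylate | COC(=O)C1=CC(C(=O)OC)(C(=O)OC)CCC1=O | intermediate
7 | 2,4,6-trivinylcyclotriboroxane–pyridine complex | C=CB1OB(C=C)OB(C=C)O1.c1ccncc1 | starting material
8 | trimethyl (2R)-4-oxo-2-vinylcyclohexane-1,1,3-tricarboxylate (C5 set; C4 epimerisable) | COC(=O)C1C(=O)CCC(C(=O)OC)(C(=O)OC)[C@@H]1C=C | intermediate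
9 | trimethyl (2R,3S)-3-methyl-4-oxo-2-vinylcyclohexane-1,1,3-tricarboxylate (methyl trans to vinyl) | C[C@@]1(C(=O)OC)C(=O)CCC(C(=O)OC)(C(=O)OC)[C@@H]1C=C | intermediate
10 | trimethyl (2R,3S,4S)-4-hydroxy-3-methyl-2-vinylcyclohexane-1,1,3-tricarboxylate (OH cis to methyl, trans to vinyl) | C[C@@]1(C(=O)OC)[C@@H](O)CCC(C(=O)OC)(C(=O)OC)[C@@H]1C=C | intermediate
11 | dimethyl 6-methyl-3-oxo-5-vinyl-2-oxabicyclo[2.2.2]octane-4,6-dicarboxylate (ring-A centres as in 10) | C[C@@]1(C(=O)OC)[C@@H]2CC[C@@](C(=O)OC)(C(=O)O2)[C@@H]1C=C | intermediate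
12 | dimethyl 4-hydroxy-1-(hydroxymethyl)-3-methyl-2-vinylcyclohexane-1,3-dicarboxylate (hydroxymethyl cis to the ring hydroxyl, trans to vinyl) | C[C@@]1(C(=O)OC)[C@@H](O)CC[C@@](C(=O)OC)(CO)[C@@H]1C=C | intermediate
13 | bis(tert-butyldimethylsilyl) ether of 12 | C[C@@]1(C(=O)OC)[C@@H](O[Si](C)(C)C(C)(C)C)CC[C@@](C(=O)OC)(CO[Si](C)(C)C(C)(C)C)[C@@H]1C=C | intermediate
14 | primary alcohol (2-hydroxyethyl on C5; ring A as in 13) | C[C@@]1(C(=O)OC)[C@@H](O[Si](C)(C)C(C)(C)C)CC[C@@](C(=O)OC)(CO[Si](C)(C)C(C)(C)C)[C@@H]1CCO | intermediate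
15 | carboxylic acid (carboxymethyl on C5; ring A as in 13) | C[C@@]1(C(=O)OC)[C@@H](O[Si](C)(C)C(C)(C)C)CC[C@@](C(=O)OC)(CO[Si](C)(C)C(C)(C)C)[C@@H]1CC(=O)O | intermediate
16 | (R)-4-benzyl-2-oxazolidinone | O=C1N[C@H](Cc2ccccc2)CO1 | starting material
17 | mixed pivalic anhydride of 15 | C[C@@]1(C(=O)OC)[C@@H](O[Si](C)(C)C(C)(C)C)CC[C@@](C(=O)OC)(CO[Si](C)(C)C(C)(C)C)[C@@H]1CC(=O)OC(=O)C(C)(C)C | intermediate (not isolated)
18 | N-acyl (R)-4-benzyl-2-oxazolidinone of 15 | C[C@@]1(C(=O)OC)[C@@H](O[Si](C)(C)C(C)(C)C)CC[C@@](C(=O)OC)(CO[Si](C)(C)C(C)(C)C)[C@@H]1CC(=O)N2C(=O)OC[C@H]2Cc3ccccc3 | intermediate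
19 | tert-butyl bromoacetate | CC(C)(C)OC(=O)CBr | starting material
20 | C6-alkylated imide (C6 as in the target; tert-butyl ester at C14) | C[C@@]1(C(=O)OC)[C@@H](O[Si](C)(C)C(C)(C)C)CC[C@@](C(=O)OC)(CO[Si](C)(C)C(C)(C)C)[C@@H]1[C@H](C(=O)N2C(=O)OC[C@H]2Cc3ccccc3)CC(=O)OC(C)(C)C | intermediate
21 | succinic half-ester (C7 acid, C14 tert-butyl ester) | C[C@@]1(C(=O)OC)[C@@H](O[Si](C)(C)C(C)(C)C)CC[C@@](C(=O)OC)(CO[Si](C)(C)C(C)(C)C)[C@@H]1[C@H](C(=O)O)CC(=O)OC(C)(C)C | intermediate
22 | propargyl bromide | C#CCBr | starting material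
23 | C8-propargylated acid (C8 epimers) | C[C@@]1(C(=O)OC)[C@@H](O[Si](C)(C)C(C)(C)C)CC[C@@](C(=O)OC)(CO[Si](C)(C)C(C)(C)C)[C@@H]1[C@H](C(=O)O)C(CC#C)C(=O)OC(C)(C)C | intermediate (not isolated)
24 | C7 methyl ester, C8 propargyl, C14 tert-butyl ester (C8 epimers) | C[C@@]1(C(=O)OC)[C@@H](O[Si](C)(C)C(C)(C)C)CC[C@@](C(=O)OC)(CO[Si](C)(C)C(C)(C)C)[C@@H]1[C@H](C(=O)OC)C(CC#C)C(=O)OC(C)(C)C | intermediate
25 | C9 primary alcohol | C[C@@]1(C(=O)OC)[C@@H](O[Si](C)(C)C(C)(C)C)CC[C@@](C(=O)OC)(CO)[C@@H]1[C@H](C(=O)OC)C(CC#C)C(=O)OC(C)(C)C | intermediate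
26 | C9 aldehyde | C[C@@]1(C(=O)OC)[C@@H](O[Si](C)(C)C(C)(C)C)CC[C@@](C(=O)OC)(C=O)[C@@H]1[C@H](C(=O)OC)C(CC#C)C(=O)OC(C)(C)C | intermediate
27 | diethyl (phenylsulfonylmethyl)phosphonate | CCOP(=O)(CS(=O)(=O)c1ccccc1)OCC | starting material
28 | (E)-vinyl sulfone on C10 | C[C@@]1(C(=O)OC)[C@@H](O[Si](C)(C)C(C)(C)C)CC[C@@](C(=O)OC)(/C=C/S(=O)(=O)c2ccccc2)[C@@H]1[C@H](C(=O)OC)C(CC#C)C(=O)OC(C)(C)C | intermediate
29 | C14 carboxylic acid | C[C@@]1(C(=O)OC)[C@@H](O[Si](C)(C)C(C)(C)C)CC[C@@](C(=O)OC)(/C=C/S(=O)(=O)c2ccccc2)[C@@H]1[C@H](C(=O)OC)C(CC#C)C(=O)O | intermediate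
30 | tributyl(vinyl)stannane | C=C[Sn](CCCC)(CCCC)CCCC | starting material
31 | C14 acid chloride | C[C@@]1(C(=O)OC)[C@@H](O[Si](C)(C)C(C)(C)C)CC[C@@](C(=O)OC)(/C=C/S(=O)(=O)c2ccccc2)[C@@H]1[C@H](C(=O)OC)C(CC#C)C(Cl)=O | intermediate (not isolated)
32 | vinyl ketone (C8 epimers) | C[C@@]1(C(=O)OC)[C@@H](O[Si](C)(C)C(C)(C)C)CC[C@@](C(=O)OC)(/C=C/S(=O)(=O)c2ccccc2)[C@@H]1[C@H](C(=O)OC)C(CC#C)C(=O)C=C | intermediate
33 | silyl dienol ether (C6 trans to the C13 vinyl group) | C[C@@]1(C(=O)OC)[C@@H](O[Si](C)(C)C(C)(C)C)CC[C@@](C(=O)OC)(/C=C/S(=O)(=O)c2ccccc2)[C@@H]1[C@H](C(=O)OC)/C(CC#C)=C(/C=C)O[Si](C)(C)C(C)(C)C | intermediate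
34 | tricyclic silyl enol ether (rings A, B, C; A/B trans, B/C cis; sulfone trans to C10 on ring C) | C[C@]1(C(=O)OC)[C@H]2[C@H](C(=O)OC)[C@@]3(CC#C)C(O[Si](C)(C)C(C)(C)C)=CC[C@H](S(=O)(=O)c4ccccc4)[C@H]3[C@]2(C(=O)OC)CC[C@@H]1O[Si](C)(C)C(C)(C)C | intermediate
35 | tetracyclic C14 ketone with C16=C17 exo-methylene | C[C@]1(C(=O)OC)[C@H]2[C@H](C(=O)OC)[C@@]34C(=O)[C@@H](C[C@H](S(=O)(=O)c5ccccc5)[C@H]3[C@]2(C(=O)OC)CC[C@@H]1O[Si](C)(C)C(C)(C)C)C(=C)C4 | intermediate
36 | C16 tertiary alcohol (exo OH), C14 ketone | C[C@]1(C(=O)OC)[C@H]2[C@H](C(=O)OC)[C@@]34C(=O)[C@@H](C[C@H](S(=O)(=O)c5ccccc5)[C@H]3[C@]2(C(=O)OC)CC[C@@H]1O[Si](C)(C)C(C)(C)C)[C@](C)(O)C4 | intermediate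
37 | C14 tosylhydrazone | C[C@]1(C(=O)OC)[C@H]2[C@H](C(=O)OC)[C@@]34C(=NNS(=O)(=O)c6ccc(C)cc6)[C@@H](C[C@H](S(=O)(=O)c5ccccc5)[C@H]3[C@]2(C(=O)OC)CC[C@@H]1O[Si](C)(C)C(C)(C)C)[C@](C)(O)C4 | intermediate
38 | C14 methylene compound with C11 sulfone | C[C@]1(C(=O)OC)[C@H]2[C@H](C(=O)OC)[C@@]34C[C@@H](C[C@H](S(=O)(=O)c5ccccc5)[C@H]3[C@]2(C(=O)OC)CC[C@@H]1O[Si](C)(C)C(C)(C)C)[C@](C)(O)C4 | intermediate
39 | trimethyl ester C3 tert-butyldimethylsilyl ether of the target | C[C@]1(C(=O)OC)[C@H]2[C@H](C(=O)OC)[C@@]34C[C@@H](CC[C@H]3[C@]2(C(=O)OC)CC[C@@H]1O[Si](C)(C)C(C)(C)C)[C@](C)(O)C4 | intermediate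
40 | trimethyl ester of the target | C[C@]1(C(=O)OC)[C@H]2[C@H](C(=O)OC)[C@@]34C[C@@H](CC[C@H]3[C@]2(C(=O)OC)CC[C@@H]1O)[C@](C)(O)C4 | intermediate
41 | CNP0183110.3 (3,16-dihydroxy C20-gibberellin 7,19,20-triacid) | C[C@]1(C(=O)O)[C@H]2[C@H](C(=O)O)[C@@]34C[C@@H](CC[C@H]3[C@]2(C(=O)O)CC[C@@H]1O)[C@](C)(O)C4 | target

**Step count and risks**

Total step count: 28. Longest linear sequence: 28 steps (from dimethyl malonate and methyl acrylate; all other partners are commercial).

Steps most likely to fail:

1. Step 21. The cycloaddition may be slow at the fully substituted diene terminus, so that desilylation or polymerisation of the diene competes, or the diene-face and ring-fusion selectivity may be insufficient. Fallback (anionic, stepwise): starting from vinyl ketone 32, LiN(SiMe3)2 in THF at −78 to 0 °C should form the C8 enolate, which adds to C9 of the vinyl sulfone; the resulting sulfonyl carbanion at C11 then adds to C12 of the vinyl ketone (intramolecular double Michael reaction). This gives the tricyclic ketone F1. Silylation of F1 with t-BuMe2SiOTf/Et3N, which can only enolise toward C13, returns to compound 34.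

2. Step 3. The 2-ester may slow catalyst turnover (a stable rhodium β-keto ester enolate) or erode the enantioselectivity. Fallback (racemic addition, then catalyst-controlled divergence): starting from enone 6, CH2=CHMgBr with CuBr·SMe2 (cat.) and Me3SiCl in THF at −78 °C gives 8 together with its enantiomer F2. Methylation as in step 4 gives 9 together with its enantiomer F3. The (R)-CBS reduction of step 5 then sets the same C3 configuration in both antipodes, giving 10 and the diastereomeric alcohol F4, which are separated by chromatography. The route is rejoined at compound 10, with at most half of the material.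

3. Step 6. Closure of the strained bicyclic lactone may stay incomplete, or the acid may cause side reactions of the β-hydroxy ester. Fallback (enolate route to differentiate the C10 esters): starting from alcohol 10, silylation (t-BuMe2SiOTf, 2,6-lutidine) gives the silyl ether F5. Krapcho dealkoxycarbonylation (LiCl, wet DMSO, 150 °C) gives the C10 monoester F6. Deprotonation with LiN(i-Pr)2 and formylation with 2,2,2-trifluoroethyl formate, expected trans to the C5 vinyl group but less secure in facial selectivity than the lactone relay, gives the formyl ester F7. NaBH4 reduction gives the hydroxymethyl ester F8, and silylation (t-BuMe2SiCl, imidazole) returns to compound 13.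

**Further compounds**

F1 | step 21 | tricyclic C14 ketone (rings A, B, C; C12 and C13 methylene, C11 sulfone as in 34) | C[C@]1(C(=O)OC)[C@H]2[C@H](C(=O)OC)[C@@]3(CC#C)C(=O)CC[C@H](S(=O)(=O)c4ccccc4)[C@H]3[C@]2(C(=O)OC)CC[C@@H]1O[Si](C)(C)C(C)(C)C
F2 | step 3 | trimethyl (2S)-4-oxo-2-vinylcyclohexane-1,1,3-tricarboxylate (enantiomer of 8) | COC(=O)C1C(=O)CCC(C(=O)OC)(C(=O)OC)[C@H]1C=C
F3 | step 3 | trimethyl (2S,3R)-3-methyl-4-oxo-2-vinylcyclohexane-1,1,3-tricarboxylate (enantiomer of 9) | C[C@]1(C(=O)OC)C(=O)CCC(C(=O)OC)(C(=O)OC)[C@H]1C=C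
F4 | step 3 | trimethyl (2S,3R,4S)-4-hydroxy-3-methyl-2-vinylcyclohexane-1,1,3-tricarboxylate (diastereomer of 10) | C[C@]1(C(=O)OC)[C@@H](O)CCC(C(=O)OC)(C(=O)OC)[C@H]1C=C
F5 | step 6 | tert-butyldimethylsilyl ether of 10 | C[C@@]1(C(=O)OC)[C@@H](O[Si](C)(C)C(C)(C)C)CCC(C(=O)OC)(C(=O)OC)[C@@H]1C=C
F6 | step 6 | C10 monoester of F5 (C10 epimers) | C[C@@]1(C(=O)OC)[C@@H](O[Si](C)(C)C(C)(C)C)CCC(C(=O)OC)[C@@H]1C=C
F7 | step 6 | C10 formyl ester (formyl trans to vinyl) | C[C@@]1(C(=O)OC)[C@@H](O[Si](C)(C)C(C)(C)C)CC[C@@](C(=O)OC)(C=O)[C@@H]1C=C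
F8 | step 6 | C10 hydroxymethyl ester, C3 silyl ether | C[C@@]1(C(=O)OC)[C@@H](O[Si](C)(C)C(C)(C)C)CC[C@@](C(=O)OC)(CO)[C@@H]1C=C
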